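4 questions are put, and I try to answer them with one number read from the two earlier runs.

in all of them: L 11 mM
- green: G 6 mM; temperature 8 °C; run made earlier
- ochre: G 24 mM; temperature 24 °C; run made earlier
- cedar: G 12.1 mM; temperature 30 °C; time 2.5 d
- elm: G 12.1 mM; temperature 15 °C; time 2.5 d
- ash: G 12.1 mM; temperature 0 °C; time 2.5 d

| run | time / d | Z / % | L / % |
|---|---|---|---|
| green | 0.500 | 18.1 | 0.3 |
| green | 1.67 | 16.7 | 0.7 |
| green | 2.50 | 16.7 | 0.1 |
| green | 4.00 | 16.7 | 0 |
| green | 6.00 | 16.5 | 0 |
| green | 8.00 | 16.3 | 0 |
| ochre | 0.208 | 32.0 | 0 |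
| ochre | 0.333 | 31.2 | 0 |
| ochre | 0.500 | 32.9 | 0 |
| ochre | 0.833 | 32.1 | 0 |
| ochre | 1.67 | 32.2 | 0.2 |
| ochre | 2.50 | 31.8 | 0 |

(standard deviation of a reading: 0.5 percentage points)

- the flask with the highest amount of Z, in percent of the L charged ("all alike" if they lie within 1.5 percentage points) (cedar / elm / ash / all alike)
- final Z, as a percentage of the L charged, in cedar
- final Z, as a percentage of the L charged, in elm
- final Z, as a percentage of the L charged, in ash



I work in fractions of the L charged and in equivalents of G to L. In either run L reads no more than 0.7%, so the Z fraction at 2.5 d is what counts. Both runs have a reading at that time: green gives 16.7% at 0.545 equivalents, and ochre gives 31.8% at 2.18. In logarithms the yield rises by 0.280 while the charge rises by 0.602. Their quotient, the slope of log yield against log equivalents of G, is an apparent order of the yield in G, 0.465. Going down from ochre to 1.10 equivalents is −0.297 in the logarithm, which the slope turns into −0.138, a factor of 0.727. So I get 0.231.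

The weak link is temperature, since the slope also contains the step from 8 °C to 24 °C. Elm is an interpolation: its charge sits close to the logarithmic middle, 1.09 equivalents, and its 15 °C lies between the temperatures of the two runs. The temperatures of cedar and ash lie outside them. One clue remains: green's first reading stands 1.4 percentage points above its reading at 2.5 d, against a scatter of 0.5 points, which I take as a weak hint that Z drifts down slowly in green. I add that to ash, giving 0.245. Against the margin of 1.5 points, my answer is "all alike".

The forecast differs: 17.5%, 24.0% and 33.0%, with ash highest, on its own ground that “warming hurts selectivity”.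

The flasks give 23.7% in cedar, 24.4% in elm and 28.1% in ash, so ash is highest.

    L → Q (k = 6.30 × 10⁻⁴ s⁻¹, Ea = 72.0 kJ mol⁻¹)
    G + Q → Z (k = 0.00190 M⁻¹ s⁻¹, Ea = 61.0 kJ mol⁻¹)
    2 Q → E (k = 0.00220 M⁻¹ s⁻¹, Ea = 62.0 kJ mol⁻¹)
    Z ⇌ J (K = 0.990, k = 6.00 × 10⁻⁶ s⁻¹, Ea = 86.0 kJ mol⁻¹, ΔH = 2.00 kJ mol⁻¹)
    (constants at 0 °C)

In elm, the step of G with Q had 86% of its turnover up to 2.5 d behind it by 0.250 d, and half of the turnover of Z into J up to that time was done by 0.201 d. In ash, Z was still falling as J grew: 31.8% at 1.25 d, 28.1% at 2.50 d and 25.3% at 25.0 d. The slope's 0.231 lies 1.3 points below elm and 5 points below ash. For a neighbour flask, which is elm with 30 mM of G, the slope gives 0.353; the flask gives 35.1%.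

All runs were generated by integration for substances that don't exist; noise was put on by code.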